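**Plan**

- Retrosynthetic cuts: the acetate and methacrylate C–O bonds, the lactone O6–C12 bond and C10–C14 (formyl from CO on an enol triflate) go first. Then C2–C3 is cut while C5–C10 is reconnected, which folds the ten-membered ring into a cyclohexanol. C4–C5 (epoxide opening), C1=C2 (Wittig) and C11=C13 (Mannich) lead back to an arene.
- Enabling feature: ring atoms C10=C1–C2–C3–C4=C5 form a cyclodeca-1,5-diene, so the σ-bond C2–C3 can be made by a [3,3] shift that spends the transannular bond C5–C10 of a six-membered ring (C5–C10).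
- Forward order of rings: the benzene ring becomes the six-membered carbocycle (Birch). A temporary cis-γ-lactone on O8, a seven-membered acetal and a seven-membered silylene come and go. The ten-membered ring arises by 6→10 expansion and the trans-γ-lactone closes near the end.
- Stereochemistry: C7/C8 (absolute) come from a catalyst-controlled bromolactonisation, and C6/C9 from singlet oxygen adding anti to that lactone. O10 comes from a directed epoxidation anti to the silyloxy groups and C5 from SN2 inversion. These two centres are then traded for the two ring-olefin geometries in a chair transition state enforced by a trans-fused O6–Si–O12 tether.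

Key step: step 18

Assumption: the hydroquinidine-derived catalyst of step 2 is taken to give the antipode drawn for 3; if it favours the other enantiotopic alkene, the hydroquinine-derived pseudo-enantiomer (DHQ)2PHAL is used instead with nothing else changed.

Locants and descriptors: atoms carry the numbers they have in the target (C1–C15). On the carbocycle, α is the face of O6 and O9 and β the face of O8 and C11 (so H7 is α).

**Route**

Step 1
Reactants: 1 methyl 4-(carboxymethyl)benzoate
Product: 2 methyl 4-(carboxymethyl)cyclohexa-2,5-diene-1-carboxylate (cis/trans mixture, each isomer achiral)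
Conditions: Li, NH3(l)/THF, t-BuOH, −78 °C; then NH4Cl
Reagents that add atoms: none
Why: Birch reduction of a benzoate delivers the two hydrogens to the ester-bearing carbon and to the carbon para to it, so C10 and C7 become sp3 and the cyclohexa-2,5-diene (mirror plane through C7 and C10) offers two enantiotopic ring alkenes, while the side-chain carboxylate is inert as its lithium salt.

Step 2
Reactants: 2 methyl 4-(carboxymethyl)cyclohexa-2,5-diene-1-carboxylate
Product: 3 methyl 7-bromo-2-oxo-2,3,3a,6,7,7a-hexahydro-1-benzofuran-6-carboxylate (cis-fused 8β,12-lactone, 9α-Br, both C10 epimers)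
Conditions: N-bromosuccinimide, hydroquinidine 1,4-phthalazinediyl diether [(DHQD)2PHAL] (10 mol %), CHCl3/hexane, −40 °C
Reagents that add atoms: N-bromosuccinimide, O=C1CCC(=O)N1Br
Why: Catalytic enantioselective 5-exo bromolactonisation desymmetrises the diene: the amine catalyst selects one of the two enantiotopic alkenes, and anti addition of bromine and carboxylate across C8=C9 fixes O8 cis to the C7 side chain (cis-fused γ-lactone) and Br9 trans to O8, which sets the absolute configuration of C7 and C8 for the whole route.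

Step 3
Reactants: 3 bromolactone
Product: 4 methyl 2-oxo-2,3,3a,7a-tetrahydro-1-benzofuran-6-carboxylate (cis-fused 8β,12-lactone; C5=C6 and C9=C10, ester on C10)
Conditions: DBU, CH2Cl2, 0 °C
Reagents that add atoms: none
Why: E1cB dehydrobromination: H10 is α to the ester and allylic, so either C10 epimer is deprotonated and expels the β-bromide from C9, giving the C9=C10–C5=C6 dienoate without touching C7 or C8.

Step 4
Reactants: 4 diene lactone
Product: 6 methyl 4,7-dihydroxy-2-oxo-2,3,3a,4,7,7a-hexahydro-1-benzofuran-6-carboxylate (6α-OH and 9α-OH; C5=C10), via endoperoxide 5 (not isolated)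
Conditions: O2, tetraphenylporphyrin (cat.), hν, CH2Cl2, −20 °C; then thiourea, MeOH, 20 °C
Reagents that add atoms: dioxygen, O=O
Why: Singlet oxygen adds to the s-cis cyclohexa-1,3-diene in a [4+2] cycloaddition from the face opposite the cis-fused lactone, so the new C6–O and C9–O bonds are both α (cis to each other and trans to C7–C11 and C8–O), and thiourea then reduces only the O–O bond of the endoperoxide.

Step 5
Reactants: 6 diol
Product: 7 6α,9α-bis(tert-butyldimethylsilyl) ether of 6
Conditions: t-BuMe2SiOTf, 2,6-lutidine, CH2Cl2, 0 °C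
Reagents that add atoms: tert-butyldimethylsilyl trifluoromethanesulfonate, CC(C)(C)[Si](C)(C)OS(=O)(=O)C(F)(F)F
Why: Silyl triflate silylation of the two secondary allylic alcohols protects them for the enolate step and removes any ring hydroxyl that could later steer an oxidant to the α face.

Step 6
Reactants: 7 bis-silyl ether; 8 N,N-dimethylmethyleneiminium iodide
Product: 10 11-(dimethylaminomethyl) lactone (C11 configuration not controlled), via lithium enolate 9 (not isolated)
Conditions: LiN(iPr)2, THF, −78 °C; then 8, −78 → 0 °C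
Reagents that add atoms: N,N-dimethylmethyleneiminium iodide, C=[N+](C)C.[I-]
Why: Kinetic deprotonation of the lactone methylene (C11) and Mannich-type aminomethylation of the lithium enolate with the preformed iminium salt brings in C13; the new C11 stereocentre is erased in the next step.

Step 7
Reactants: 10 Mannich base
Product: 12 11(13)-methylene-8β,12-lactone (6α,9α-bis-silyl ether; C5=C10–CO2Me), via ammonium iodide 11 (not isolated)
Conditions: MeI, MeOH, 20 °C; then NaHCO3 (aq), EtOAc
Reagents that add atoms: none
Why: Exhaustive N-methylation followed by base-induced E1cB (Hofmann-type) loss of trimethylamine unveils the 11(13)-methylene group.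

Step 8
Reactants: 12 α-methylene lactone
Product: 13 triol (C1–OH and C12–OH primary allylic, 8β-OH; 6α,9α-bis-silyl ether)
Conditions: iBu2AlH (excess), CH2Cl2, −78 → 0 °C; aq. potassium sodium tartrate
Reagents that add atoms: none
Why: The aluminium hydride reduces both carbonyl groups by 1,2-addition, the enoate to the C1 allylic alcohol and the α-methylene lactone through its lactol to the 2-methylene-1,4-diol (O8–H and C12–OH), a standard reduction that leaves the silyl ethers and all stereocentres untouched.

Step 9
Reactants: 13 triol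
Product: 14 8,12-O-(4-methoxybenzylidene) acetal of 13 (cis-fused 1,3-dioxepane; C1–OH free; acetal carbon epimers)
Conditions: 4-MeOC6H4CH(OMe)2, camphorsulfonic acid (cat.), CH2Cl2, 4 Å sieves, 0 → 20 °C
Reagents that add atoms: 4-methoxybenzaldehyde dimethyl acetal, COc1ccc(C(OC)OC)cc1
Why: Acid-catalysed transacetalisation under thermodynamic control ties the cis 1,4-diol O8/O12 into a fused seven-membered acetal (an acetal through O1 would be bridged across C8–C10), which hides the 11(13)-allylic alcohol, leaves only the C1 alcohol free and pre-installs the benzyl-type ether of O8; the acetal carbon epimers converge in step 14.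

Step 10
Reactants: 14 acetal
Product: 15 5β,10β-epoxide of 14
Conditions: VO(acac)2 (5 mol %), t-BuOOH, CH2Cl2, 0 °C
Reagents that add atoms: tert-butyl hydroperoxide, CC(C)(C)OO
Why: Hydroxyl-directed vanadium-catalysed epoxidation acts only on the alkene that carries a free allylic alcohol (C5=C10) and delivers oxygen to the β face, anti to the allylic silyloxy groups on C6 and C9, which sets O10 β.

Step 11
Reactants: 15 epoxy alcohol; 16 isopropenylmagnesium bromide
Product: 17 5α-isopropenyl-10β-hydroxy-10α-(hydroxymethyl) cyclohexane (acetal and silyl ethers as in 15)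
Conditions: 16 (excess), CuI (20 mol %), THF, −30 → 0 °C; then NH4Cl (aq)
Reagents that add atoms: isopropenylmagnesium bromide, C=C(C)[Mg]Br
Why: Copper-catalysed Grignard opening of the epoxy alcohol is an SN2 attack at the secondary C5 (C10 is fully substituted) anti to the oxirane oxygen, a trans-diaxial (Fürst–Plattner) opening that puts isopropenyl α at C5 with inversion and leaves the 10β-hydroxyl, the trans-diaxial pair needed later.

Step 12
Reactants: 17 diol
Product: 18 10β-hydroxy-10α-carbaldehyde
Conditions: Dess–Martin periodinane, pyridine, CH2Cl2, 0 °C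
Reagents that add atoms: none
Why: Dess–Martin oxidation converts the primary alcohol of the 1,2-diol into the aldehyde, while the tertiary C10 alcohol cannot be oxidised and the quaternary α-carbon excludes epimerisation.

Step 13
Reactants: 18 hydroxy aldehyde; 19 methyltriphenylphosphonium bromide
Product: 20 10α-vinyl-10β-ol (5α-isopropenyl; acetal and silyl ethers retained)
Conditions: 19, KN(SiMe3)2, THF, 0 °C; then 18, −78 → 0 °C
Reagents that add atoms: methyltriphenylphosphonium bromide, C[P+](c1ccccc1)(c1ccccc1)c1ccccc1.[Br-]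
Why: Wittig methylenation of the α-hydroxy aldehyde (excess ylide also deprotonates the tertiary alcohol) gives the 10α-vinyl group and completes the cis-1-vinyl-2-isopropenyl carbinol without touching a stereocentre.

Step 14
Reactants: 20 vinyl carbinol
Product: 21 8β-O-(4-methoxybenzyl) ether with free C12–OH
Conditions: iBu2AlH, CH2Cl2, −78 → 0 °C
Reagents that add atoms: none
Why: Regioselective reductive opening of the benzylidene-type acetal: aluminium coordinates the less hindered primary O12 and hydride is delivered to the acetal carbon, so the 4-methoxybenzyl group stays on the secondary O8 and C12–OH is freed.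

Step 15
Reactants: 21 bis-silyl ether
Product: 22 tetraol (6α-OH, 9α-OH, 10β-OH, C12–OH; 8β-O-4-methoxybenzyl)
Conditions: Bu4NF, THF, 20 °C
Reagents that add atoms: none
Why: Fluoride-induced desilylation removes both secondary silyl ethers so that O6 can enter the tether; the 4-methoxybenzyl ether and the alkenes are inert.

Step 16
Reactants: 22 tetraol
Product: 23 6,12-O-(di-tert-butylsilylene) derivative (trans-fused 1,3-dioxa-2-silepane; 9α-OH and 10β-OH free)
Conditions: t-Bu2Si(OTf)2, 2,6-lutidine, CH2Cl2, −40 → 0 °C
Reagents that add atoms: di-tert-butylsilyl bis(trifluoromethanesulfonate), CC(C)(C)[Si](OS(=O)(=O)C(F)(F)F)(OS(=O)(=O)C(F)(F)F)C(C)(C)C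
Why: Silylene formation: the bis-triflate silylates the primary C12 alcohol first and the remaining Si–OTf then closes on O6, the only hydroxyl within reach, giving a seven-membered ring that is trans-fused to the carbocycle and therefore holds O6 and C11 diequatorial.

Step 17
Reactants: 23 silylene diol
Product: 24 9α-O-triethylsilyl ether of 23 (cis-1-vinyl-2-isopropenylcyclohexanol; 10β-OH free)
Conditions: Et3SiCl, imidazole, 4-dimethylaminopyridine (cat.), DMF, 0 → 20 °C
Reagents that add atoms: chlorotriethylsilane, CC[Si](Cl)(CC)CC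
Why: Silyl chloride/imidazole silylation discriminates the secondary O9–H from the tertiary allylic C10–OH, which must stay free for the rearrangement.

Step 18
Reactants: 24 cis-1-vinyl-2-isopropenylcyclohexanol
Product: 27 cyclodeca-1(10),4-dien-10-yl triflate (1(10)E with C2 cis to C9; 4E), via potassium alkoxide 25 (not isolated), via potassium enolate 26 (not isolated)
Conditions: KN(SiMe3)2, 18-crown-6, THF, −78 → 20 °C; then PhNTf2, −78 → 0 °C
Reagents that add atoms: N-phenylbis(trifluoromethanesulfonimide), O=S(=O)(N(c1ccccc1)S(=O)(=O)C(F)(F)F)C(F)(F)F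
Why: KN(SiMe3)2/18-crown-6 turns the tertiary alcohol into a dissociated potassium alkoxide (25), which undergoes an anionic oxy-Cope ([3,3]-sigmatropic) rearrangement in which C2 of the vinyl group bonds to C3 of the isopropenyl group while the ring bond C5–C10 breaks, and the enolate so formed (26, O on C10, C1=C10) is sulfonylated on oxygen by PhNTf2. The closest known reaction type is the anionic oxy-Cope rearrangement of 1,2-dialkenylcyclohexanols to cyclodec-5-enone enolates with in situ trapping of the regiodefined enolate. The ten-membered ring is not closed end to end but arises by 6→10 ring expansion, the six-membered carbocycle (C5–C10) being opened across its C5–C10 bond as the six-centre chair forms C2–C3. No stereocentre is created: C5 and C10 are consumed, and their relative configuration (10β-O axial, 5α-isopropenyl axial, vinyl equatorial) places O10 pseudo-equatorial and H5 pseudo-axial in the chair, which puts C9 cis to C2 across C1=C10 and C6 trans to C3 across C4=C5, while C6–C9 are spectators. The step needs this chair rather than the alternative one (vinyl axial, isopropenyl equatorial, leading to the 4Z/ring-trans isomer) and needs the kinetic C1 enolate; the first is secured by the trans-fused O6–Si–O12 ring, which can only span diequatorial substituents on C6/C7 and so fixes the conformer with axial isopropenyl and axial O10, the second by triflating cold in the absence of a proton source. With O9 (silyl ether) and O10 trans-diaxial, O→O silyl transfer to the alkoxide is geometrically excluded, and O8 carries a non-migrating benzyl-type ether.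

Step 19
Reactants: 27 enol triflate; 28 carbon monoxide
Product: 29 14-aldehyde (C10–CHO; silylene, triethylsilyl and 4-methoxybenzyl groups retained)
Conditions: Pd(PPh3)4 (5 mol %), CO (3 atm), Bu3SnH (slow addition), THF, 50 °C
Reagents that add atoms: carbon monoxide, [C-]#[O+]
Why: Palladium-catalysed reductive carbonylation (formylation) of the enol triflate: oxidative addition of zerovalent palladium with retention of olefin geometry, CO insertion and hydride transfer from tin give the 14-aldehyde directly with C1=C10 unchanged.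

Step 20
Reactants: 29 enal
Product: 30 6α,9α,12-triol 14-aldehyde (8β-O-4-methoxybenzyl)
Conditions: HF·pyridine, pyridine, THF, 0 → 20 °C
Reagents that add atoms: none
Why: Fluoride cleaves the seven-membered silylene and the triethylsilyl ether in one operation under buffered conditions that the enal and the 4-methoxybenzyl ether tolerate.

Step 21
Reactants: 30 triol
Product: 32 12,6α-olide (trans-fused α-methylene-γ-lactone; 9α-OH; 8β-O-4-methoxybenzyl; 14-aldehyde), via lactol 31 (not isolated)
Conditions: TEMPO (20 mol %), PhI(OAc)2, CH2Cl2, 20 °C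
Reagents that add atoms: none
Why: Nitroxyl-catalysed oxidation is selective for the primary allylic C12 alcohol; the resulting enal is captured by O6–H as the lactol, which is oxidised on to the α-methylene-γ-lactone (oxidative lactonisation of a 1,4-diol), the trans ring fusion being fixed by the existing C6 and C7 centres while the secondary O9–H is left.

Step 22
Reactants: 32 hydroxy lactone; 33 acetic anhydride
Product: 34 9α-acetate
Conditions: Ac2O, pyridine, CH2Cl2, 0 → 20 °C
Reagents that add atoms: acetic anhydride, CC(=O)OC(C)=O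
Why: Acetylation of the only free hydroxyl (O9) with acetic anhydride/pyridine; no nucleophilic catalyst is used so as not to trigger allylic (SN2′) displacement next to the enal.

Step 23
Reactants: 34 acetate
Product: 35 8β-alcohol
Conditions: DDQ, CH2Cl2/pH 7 buffer, 0 °C
Reagents that add atoms: none
Why: Oxidative cleavage of the 4-methoxybenzyl ether by DDQ (benzylic hydride abstraction, then hydrolysis) frees O8 under neutral conditions compatible with the esters, the enal and the lactone.

Step 24
Reactants: 35 alcohol; 36 methacryloyl chloride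
Product: 37 (6R,7S,8S,9S)-9α-acetoxy-8β-methacryloyloxy-14-oxogermacra-1(10)E,4E,11(13)-trien-12,6α-olide (CNP0403553.1)
Conditions: 36, iPr2NEt, CH2Cl2, 0 → 20 °C
Reagents that add atoms: methacryloyl chloride, C=C(C)C(Cl)=O
Why: Acylation of the secondary O8–H with the acid chloride and a hindered amine base, run cold and without nucleophilic catalyst to limit acyl migration from O9 and addition to the two Michael acceptors, completes the target.

**Compound list**

1 | methyl 4-(carboxymethyl)benzoate | COC(=O)c1ccc(CC(=O)O)cc1 | starting material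
2 | methyl 4-(carboxymethyl)cyclohexa-2,5-diene-1-carboxylate (cis/trans mixture) | COC(=O)C1C=CC(CC(=O)O)C=C1 | intermediate
3 | bromolactone: methyl 7-bromo-2-oxo-2,3,3a,6,7,7a-hexahydro-1-benzofuran-6-carboxylate (cis-fused, Br trans to lactone O, C10 epimers) | C1=C[C@@H]2CC(=O)O[C@@H]2[C@@H](Br)C1C(=O)OC | intermediate
4 | diene lactone: methyl 2-oxo-2,3,3a,7a-tetrahydro-1-benzofuran-6-carboxylate (cis-fused) | C1=C[C@@H]2CC(=O)O[C@@H]2C=C1C(=O)OC | intermediate
5 | 6α,9α-endoperoxide of 4 | C=1[C@@H]2[C@@H]3CC(=O)O[C@@H]3[C@@H](OO2)C=1C(=O)OC | intermediate (not isolated)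
6 | 6α,9α-diol (8β,12-lactone, C5=C10–CO2Me) | COC(=O)C1=C[C@@H](O)[C@@H]2CC(=O)O[C@@H]2[C@H]1O | intermediate
7 | 6α,9α-bis(tert-butyldimethylsilyl) ether of 6 | COC(=O)C1=C[C@@H](O[Si](C)(C)C(C)(C)C)[C@@H]2CC(=O)O[C@@H]2[C@H]1O[Si](C)(C)C(C)(C)C | intermediate
8 | N,N-dimethylmethyleneiminium iodide | C=[N+](C)C.[I-] | starting material
9 | lithium enolate of lactone 7 | COC(=O)C1=C[C@@H](O[Si](C)(C)C(C)(C)C)[C@@H]2C=C([O-])O[C@@H]2[C@H]1O[Si](C)(C)C(C)(C)C.[Li+] | intermediate (not isolated)
10 | 11-(dimethylaminomethyl) lactone (C11 not controlled) | COC(=O)C1=C[C@@H](O[Si](C)(C)C(C)(C)C)[C@@H]2C(CN(C)C)C(=O)O[C@@H]2[C@H]1O[Si](C)(C)C(C)(C)C | intermediate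
11 | trimethylammonium iodide of 10 | COC(=O)C1=C[C@@H](O[Si](C)(C)C(C)(C)C)[C@@H]2C(C[N+](C)(C)C)C(=O)O[C@@H]2[C@H]1O[Si](C)(C)C(C)(C)C.[I-] | intermediate (not isolated)
12 | 11(13)-methylene-8β,12-lactone | COC(=O)C1=C[C@@H](O[Si](C)(C)C(C)(C)C)[C@@H]2C(=C)C(=O)O[C@@H]2[C@H]1O[Si](C)(C)C(C)(C)C | intermediate
13 | triol (C1–OH, C12–OH, 8β-OH; 6α,9α-bis-silyl ether) | OCC1=C[C@@H](O[Si](C)(C)C(C)(C)C)[C@H](C(=C)CO)[C@H](O)[C@H]1O[Si](C)(C)C(C)(C)C | intermediate
14 | 8,12-O-(4-methoxybenzylidene) acetal (acetal carbon epimers) | OCC1=C[C@@H](O[Si](C)(C)C(C)(C)C)[C@@H]2C(=C)COC(c3ccc(OC)cc3)O[C@@H]2[C@H]1O[Si](C)(C)C(C)(C)C | intermediate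
15 | 5β,10β-epoxy alcohol | [C@@H]1(O2)[C@@H](O[Si](C)(C)C(C)(C)C)[C@@H]3C(=C)COC(c4ccc(OC)cc4)O[C@@H]3[C@@H](O[Si](C)(C)C(C)(C)C)[C@@]12CO | intermediate
16 | isopropenylmagnesium bromide | C=C(C)[Mg]Br | starting material
17 | 5α-isopropenyl-10β-hydroxy-10α-(hydroxymethyl) compound | [C@H]1(C(C)=C)[C@@H](O[Si](C)(C)C(C)(C)C)[C@@H]3C(=C)COC(c4ccc(OC)cc4)O[C@@H]3[C@@H](O[Si](C)(C)C(C)(C)C)[C@@]1(O)CO | intermediate
18 | 10β-hydroxy-10α-carbaldehyde | [C@H]1(C(C)=C)[C@@H](O[Si](C)(C)C(C)(C)C)[C@@H]3C(=C)COC(c4ccc(OC)cc4)O[C@@H]3[C@@H](O[Si](C)(C)C(C)(C)C)[C@@]1(O)C=O | intermediate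
19 | methyltriphenylphosphonium bromide | C[P+](c1ccccc1)(c1ccccc1)c1ccccc1.[Br-] | starting material
20 | 10α-vinyl-10β-ol (acetal, bis-silyl ether) | [C@H]1(C(C)=C)[C@@H](O[Si](C)(C)C(C)(C)C)[C@@H]3C(=C)COC(c4ccc(OC)cc4)O[C@@H]3[C@@H](O[Si](C)(C)C(C)(C)C)[C@@]1(O)C=C | intermediate
21 | 8β-O-(4-methoxybenzyl) ether, C12–OH free | [C@H]1(C(C)=C)[C@@H](O[Si](C)(C)C(C)(C)C)[C@H](C(=C)CO)[C@H](OCc2ccc(OC)cc2)[C@@H](O[Si](C)(C)C(C)(C)C)[C@@]1(O)C=C | intermediate
22 | tetraol (6α, 9α, 10β, C12) | [C@H]1(C(C)=C)[C@@H](O)[C@H](C(=C)CO)[C@H](OCc2ccc(OC)cc2)[C@@H](O)[C@@]1(O)C=C | intermediate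
23 | 6,12-O-(di-tert-butylsilylene) diol | [C@H]1(C(C)=C)[C@H]2O[Si](C(C)(C)C)(C(C)(C)C)OCC(=C)[C@@H]2[C@H](OCc3ccc(OC)cc3)[C@@H](O)[C@@]1(O)C=C | intermediate
24 | cis-1-vinyl-2-isopropenylcyclohexanol (9α-O-triethylsilyl, 8β-O-4-methoxybenzyl, 6,12-O-silylene) | [C@H]1(C(C)=C)[C@H]2O[Si](C(C)(C)C)(C(C)(C)C)OCC(=C)[C@@H]2[C@H](OCc3ccc(OC)cc3)[C@@H](O[Si](CC)(CC)CC)[C@@]1(O)C=C | intermediate
25 | potassium alkoxide of 24 | [C@H]1(C(C)=C)[C@H]2O[Si](C(C)(C)C)(C(C)(C)C)OCC(=C)[C@@H]2[C@H](OCc3ccc(OC)cc3)[C@@H](O[Si](CC)(CC)CC)[C@@]1([O-])C=C.[K+] | intermediate (not isolated)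
26 | potassium cyclodeca-1(10),4-dien-10-olate | COc1ccc(CO[C@H]2[C@H]3C(=C)CO[Si](C(C)(C)C)(C(C)(C)C)O[C@@H]3/C=C(\C)CC/C=C(/[O-])[C@@H]2O[Si](CC)(CC)CC)cc1.[K+] | intermediate (not isolated)
27 | cyclodeca-1(10),4-dien-10-yl triflate | COc1ccc(CO[C@H]2[C@H]3C(=C)CO[Si](C(C)(C)C)(C(C)(C)C)O[C@@H]3/C=C(\C)CC/C=C(/OS(=O)(=O)C(F)(F)F)[C@@H]2O[Si](CC)(CC)CC)cc1 | intermediate
28 | carbon monoxide | [C-]#[O+] | starting material
29 | 14-aldehyde | COc1ccc(CO[C@H]2[C@H]3C(=C)CO[Si](C(C)(C)C)(C(C)(C)C)O[C@@H]3/C=C(\C)CC/C=C(/C=O)[C@@H]2O[Si](CC)(CC)CC)cc1 | intermediate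
30 | 6α,9α,12-triol 14-aldehyde | COc1ccc(CO[C@H]2[C@@H](C(=C)CO)[C@H](O)/C=C(\C)CC/C=C(/C=O)[C@@H]2O)cc1 | intermediate
31 | 6α,12-lactol | COc1ccc(CO[C@H]2[C@H]3C(=C)C(O)O[C@@H]3/C=C(\C)CC/C=C(/C=O)[C@@H]2O)cc1 | intermediate (not isolated)
32 | 12,6α-olide, 9α-OH, 8β-O-(4-methoxybenzyl) | COc1ccc(CO[C@H]2[C@H]3C(=C)C(=O)O[C@@H]3/C=C(\C)CC/C=C(/C=O)[C@@H]2O)cc1 | intermediate
33 | acetic anhydride | CC(=O)OC(C)=O | starting material
34 | 9α-acetate, 8β-O-(4-methoxybenzyl) | COc1ccc(CO[C@H]2[C@H]3C(=C)C(=O)O[C@@H]3/C=C(\C)CC/C=C(/C=O)[C@@H]2OC(C)=O)cc1 | intermediate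
35 | 9α-acetoxy-8β-hydroxy-14-oxo-12,6α-olide | O[C@H]1[C@H]2C(=C)C(=O)O[C@@H]2/C=C(\C)CC/C=C(/C=O)[C@@H]1OC(C)=O | intermediate
36 | methacryloyl chloride | C=C(C)C(Cl)=O | starting material
37 | CNP0403553.1 | C=C(C)C(=O)O[C@H]1[C@H]2C(=C)C(=O)O[C@@H]2/C=C(\C)CC/C=C(/C=O)[C@@H]1OC(C)=O | target

**Step count and weak points**

Total: 24 steps. Longest linear sequence: 24 steps (from 1; all other starting materials are reagents introduced in single steps).

Step 11. What may go wrong: the copper reagent has to reach C5 on the α face, next to the C6 silyloxy group and syn-axial to the C9 silyloxy group, so substitution may be outrun by Lewis-acid-induced isomerisation or Payne-type migration of the epoxy alcohol. Fallback (from 15, back at 17): a slim, linear nucleophile is used and the isopropenyl group is built afterwards. Diethylaluminium (trimethylsilyl)acetylide (ethynyltrimethylsilane, BuLi, Et2AlCl, toluene, 0 °C) should open the epoxide at C5 in the same trans-diaxial sense to give the 5α-(trimethylsilylethynyl) diol F3. K2CO3/MeOH removes the C-silyl group to give the terminal alkyne F4. Zirconium-catalysed methylalumination (Me3Al, Cp2ZrCl2, CH2Cl2; then water) places methyl on the inner alkyne carbon and hydrogen on the terminus, turning C≡CH into C(CH3)=CH2 and giving 17.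

Step 2. What may go wrong: insufficient discrimination of the two enantiotopic alkenes by the catalyst on a substrate that carries the additional ester. Fallback (from 2, back at 4): auxiliary control replaces catalyst control. The acid is condensed (EDC·HCl, HOBt, CH2Cl2) with trans-2,5-bis(methoxymethyl)pyrrolidine to the amide F1, the auxiliary antipode being chosen to match the required sense. Iodolactonisation of F1 (I2, THF/H2O, 0 °C) runs through an iminium lactone in which the C2-symmetric amide differentiates the two alkenes. Hydrolysis releases the auxiliary and gives the iodolactone F2 (the iodo analogue of 3), which DBU converts into 4 as in step 3.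

Step 18. What may go wrong: base-induced side reactions of the hindered potassium alkoxide (fragmentation or silyl scrambling) or loss of enolate regio-integrity before triflation. Fallback (from 24, back at 27): the rearrangement is run without base as a siloxy-Cope. Me3SiOTf/2,6-lutidine gives the tertiary trimethylsilyl ether F5, which on heating (o-dichlorobenzene, 180 °C) should rearrange through the same tether-enforced chair to the trimethylsilyl enol ether F6. MeLi (THF, 0 °C) then releases the lithium enolate regiospecifically and PhNTf2 gives 27.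

Further compounds
F1 | step 2 | amide of 2 with trans-2,5-bis(methoxymethyl)pyrrolidine (one enantiomer; its configuration not encoded in the SMILES) | COC(=O)C1C=CC(CC(=O)N2C(COC)CCC2COC)C=C1
F2 | step 2 | iodolactone (iodo analogue of 3, C10 epimers) | C1=C[C@@H]2CC(=O)O[C@@H]2[C@@H](I)C1C(=O)OC
F3 | step 11 | 5α-(trimethylsilylethynyl)-10β-hydroxy-10α-(hydroxymethyl) compound | [C@H]1(C#C[Si](C)(C)C)[C@@H](O[Si](C)(C)C(C)(C)C)[C@@H]3C(=C)COC(c4ccc(OC)cc4)O[C@@H]3[C@@H](O[Si](C)(C)C(C)(C)C)[C@@]1(O)CO
F4 | step 11 | 5α-ethynyl-10β-hydroxy-10α-(hydroxymethyl) compound | [C@H]1(C#C)[C@@H](O[Si](C)(C)C(C)(C)C)[C@@H]3C(=C)COC(c4ccc(OC)cc4)O[C@@H]3[C@@H](O[Si](C)(C)C(C)(C)C)[C@@]1(O)CO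
F5 | step 18 | 10β-O-trimethylsilyl ether of 24 | [C@H]1(C(C)=C)[C@H]2O[Si](C(C)(C)C)(C(C)(C)C)OCC(=C)[C@@H]2[C@H](OCc3ccc(OC)cc3)[C@@H](O[Si](CC)(CC)CC)[C@@]1(O[Si](C)(C)C)C=C
F6 | step 18 | trimethylsilyl enol ether of the cyclodeca-1(10),4-dien-10-ol | COc1ccc(CO[C@H]2[C@H]3C(=C)CO[Si](C(C)(C)C)(C(C)(C)C)O[C@@H]3/C=C(\C)CC/C=C(/O[Si](C)(C)C)[C@@H]2O[Si](CC)(CC)CC)cc1
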